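**Retrosynthetic overview**

1. Target 16 is released last by hydrogenolysis of the (2R,3S)-2,3-epoxychromanone 15, which cleaves the C3–O bond alpha to the C4 ketone, the aryl benzyl ether and the benzyl carbonate but keeps C2–O. 15 comes from chromone 14 by enantioselective epoxidation, so the chromone serves as the achiral, dehydrated form of ring B and is rehydrated stereoselectively.
2. Ring B (O1–C2–C3–C4–C4a–C8a) is disconnected at C3–C4 and O1–C8a: a (3+3) annulation in one flask, C-acylation of the dianion of methyl ketone 10 by aroyl chloride 6, then displacement of the C8a fluoride by the enolate oxygen on C2.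
3. Enabling feature: the C4 carbonyl carbon sits on C4a of benzene ring A, ortho to C8a. This one carbonyl is the acylating centre for C3 and the activating group for substitution at C8a–F, and the 1,3-diketone it creates holds the C2 oxygen in reach of C8a for a six-membered closure.
4. Fragments: 6 from 3,5-difluorophenol (benzylation; lithiation/CO2 between the fluorines; carboxylate-directed replacement of one fluoride by a 3-methylbutyl Grignard reagent); 10 from triacetic acid lactone (PMB ether; lateral lithiation/acetylation).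
5. Ring order: ring A and the 2-pyranone ring C are bought, ring B is closed in step 7, the oxirane is fused on in step 9 and opened in step 10.

Key step: step 7

Assumption: C2 is a hemiketal carbon that can lose its configuration only by ring–chain tautomerism (opening of ring B to the aryl 1,3-diketone), taken to be slow for the neutral compound in aprotic media; the route therefore locks the C2–O bond in an oxirane and frees the hemiketal only in the last, neutral step.

**Step 1**
Reactants: 1 3,5-difluorophenol
Product: 2 1-(benzyloxy)-3,5-difluorobenzene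
Conditions: BnBr, K2CO3, DMF, rt
Reagents that add atoms: benzyl bromide, BrCc1ccccc1
Why: Williamson ether synthesis of the phenoxide with a benzylic bromide; the benzyl ether should survive all later bases and leaves only in the final hydrogenolysis.

**Step 2**
Reactants: 2 1-(benzyloxy)-3,5-difluorobenzene
Product: 3 4-(benzyloxy)-2,6-difluorobenzoic acid
Conditions: LiN(iPr)2, THF, −78 °C; CO2; aq. HCl
Reagents that add atoms: carbon dioxide, O=C=O
Why: Directed ortho-metalation at the C–H flanked by both fluorines (the most acidic ring position, para to the benzyloxy group) followed by carboxylation of the aryllithium, which at −78 °C should not lose LiF.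

**Step 3**
Reactants: 3 4-(benzyloxy)-2,6-difluorobenzoic acid; 4 3-methylbutylmagnesium bromide
Product: 5 4-(benzyloxy)-2-fluoro-6-(3-methylbutyl)benzoic acid
Conditions: 4 (2.5 equiv), THF, 0 → 45 °C; aq. HCl
Reagents that add atoms: none
Why: Carboxylate-directed nucleophilic aromatic substitution (addition–elimination) of an unprotected 2-fluorobenzoic acid by a Grignard reagent: the first equivalent forms the magnesium carboxylate, which delivers the second to the ortho C–F carbon, and the second fluoride should stay because the 2-alkyl-6-fluorobenzoate is more hindered and twisted.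

**Step 4**
Reactants: 5 4-(benzyloxy)-2-fluoro-6-(3-methylbutyl)benzoic acid
Product: 6 4-(benzyloxy)-2-fluoro-6-(3-methylbutyl)benzoyl chloride
Conditions: (COCl)2, cat. DMF, CH2Cl2, 0 °C → rt
Reagents that add atoms: oxalyl chloride, ClC(=O)C(Cl)=O
Why: Acid chloride formation through the chloroiminium (Vilsmeier-type) catalyst under neutral conditions that leave the benzyl ether and the aryl fluoride untouched.

**Step 5**
Reactants: 7 4-hydroxy-6-methyl-2H-pyran-2-one (triacetic acid lactone)
Product: 8 4-[(4-methoxybenzyl)oxy]-6-methyl-2H-pyran-2-one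
Conditions: 4-methoxybenzyl chloride, K2CO3, DMF, 50 °C
Reagents that add atoms: 4-methoxybenzyl chloride, COc1ccc(CCl)cc1
Why: O-alkylation of the vinylogous carboxylic acid at O4 (Williamson type), giving an ether that tolerates lithium amide bases and is later removed by mild acid.

**Step 6**
Reactants: 8 4-[(4-methoxybenzyl)oxy]-6-methyl-2H-pyran-2-one; 9 N-methoxy-N-methylacetamide
Product: 10 4-[(4-methoxybenzyl)oxy]-6-(2-oxopropyl)-2H-pyran-2-one
Conditions: LiN(iPr)2 (1.1 equiv), THF, −78 °C; then 9; aq. NH4Cl
Reagents that add atoms: none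
Why: Lateral (vinylogous) lithiation of the C6 methyl group of the 4-alkoxy-2-pyranone and Weinreb ketone synthesis, the chelated tetrahedral adduct preventing over-addition and proton transfer until work-up.

**Step 7**
Reactants: 10 4-[(4-methoxybenzyl)oxy]-6-(2-oxopropyl)-2H-pyran-2-one; 6 4-(benzyloxy)-2-fluoro-6-(3-methylbutyl)benzoyl chloride
Product: 12 7-(benzyloxy)-2-({4-[(4-methoxybenzyl)oxy]-2-oxo-2H-pyran-6-yl}methyl)-5-(3-methylbutyl)-4H-chromen-4-one, via fluoroaryl 1,3-diketone 11 (not isolated)
Conditions: 10 (2 equiv), LiN(iPr)2 (4.2 equiv), THF, −78 °C; 6 (1 equiv), −78 → 0 °C; AcOH to neutrality; solvent change to DMF, K2CO3 (1.5 equiv), 60 °C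
Reagents that add atoms: none
Why: Double deprotonation of 10 gives the 1,3-dianion, whose terminal, methyl-derived carbanion (the more basic and more nucleophilic site) attacks acid chloride 6 and forms C3–C4 (Claisen-type C-acylation of a ketone dianion), giving 1,3-diketone 11 as its enolate. After neutralisation, K2CO3 in DMF regenerates only the β-diketonate, whose oxygen on C2 attacks C8a and expels fluoride to form O1–C8a (intramolecular SNAr, the established chromone synthesis from 1-(2-fluoroaryl)-1,3-diketones). Ring B closes as a six-membered ring by addition–elimination at the sp2 carbon C8a (6-exo with respect to the C–F bond that breaks), the negative charge of the σ-complex being taken up through C4a by the C4 carbonyl, which the forming ring holds coplanar with ring A. No stereocentre is formed: C2 is left sp2 on purpose, the chromone being the stable, achiral, dehydrated form of the hemiketal that steps 9 and 10 rehydrate under stereocontrol. The step needs site selectivity in the acylation (terminal carbon over the internal pyranone-stabilised enolate and over oxygen), which the reactivity order of the dianion and the excess of 10 (it absorbs the proton transfer from the more acidic product) should secure. It also needs O- over C-arylation in the closure, which is secured by cyclising the monoanion, where the diketonate carbon C3 cannot reach C8a and the pyranonylmethylene carbon is not deprotonated; the C7 benzyloxy group, being meta to C8a, does not deactivate the fluoride position.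

**Step 8**
Reactants: 12 7-(benzyloxy)-2-({4-[(4-methoxybenzyl)oxy]-2-oxo-2H-pyran-6-yl}methyl)-5-(3-methylbutyl)-4H-chromen-4-one
Product: 14 benzyl 6-{[7-(benzyloxy)-5-(3-methylbutyl)-4-oxo-4H-chromen-2-yl]methyl}-2-oxo-2H-pyran-4-yl carbonate, via hydroxypyranone 13 (not isolated)
Conditions: TFA, anisole, CH2Cl2, 0 °C; evaporate; then CbzCl, pyridine, CH2Cl2, 0 °C
Reagents that add atoms: benzyl chloroformate, O=C(Cl)OCc1ccccc1
Why: Acidolysis of the PMB ether of a vinylogous acid (cation trapped by anisole; the aryl benzyl ether should survive) and O-acylation of the acidic pyranone hydroxyl; the exchange replaces an electron-donating ether by an electron-withdrawing, hydrogenolysable carbonate so that the pyranone enol ether does not compete with the chromone C2=C3 bond in step 9.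

**Step 9**
Reactants: 14 benzyl 6-{[7-(benzyloxy)-5-(3-methylbutyl)-4-oxo-4H-chromen-2-yl]methyl}-2-oxo-2H-pyran-4-yl carbonate
Product: 15 benzyl 6-{[(2R,3S)-7-(benzyloxy)-2,3-epoxy-5-(3-methylbutyl)-4-oxo-3,4-dihydro-2H-chromen-2-yl]methyl}-2-oxo-2H-pyran-4-yl carbonate
Conditions: trans-N,N'-bis(3,5-di-tert-butylsalicylidene)cyclohexane-1,2-diamine manganese chloride, (salen)MnCl (trivalent manganese, 10 mol %, antipode chosen for the 2R,3S configuration of 15), NMO, mCPBA, CH2Cl2, −78 °C
Reagents that add atoms: 3-chloroperoxybenzoic acid, OOC(=O)c1cccc(Cl)c1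
Why: Jacobsen–Katsuki epoxidation of the benzo-fused, trisubstituted C2=C3 bond of a chromone (chromenes and isoflavone-type chromones are established substrates): the chiral oxomanganese salen species selects the alkene face so that C2 becomes R, C3 following as S through the obligatory cis fusion of the oxirane; the sense of induction of the chosen complex is to be confirmed on the first run.

**Step 10**
Reactants: 15 benzyl 6-{[(2R,3S)-7-(benzyloxy)-2,3-epoxy-5-(3-methylbutyl)-4-oxo-3,4-dihydro-2H-chromen-2-yl]methyl}-2-oxo-2H-pyran-4-yl carbonate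
Product: 16 6-{[(2R)-2,7-dihydroxy-5-(3-methylbutyl)-4-oxo-3,4-dihydro-2H-chromen-2-yl]methyl}-4-hydroxy-2H-pyran-2-one
Conditions: H2 (1 atm), Pd/C, EtOAc, rt
Reagents that add atoms: none
Why: Heterogeneous hydrogenolysis should cleave the two benzylic C–O bonds (aryl benzyl ether; benzyl carbonate, which then loses CO2) and the oxirane C3–O bond alpha to the C4 ketone (hydrogenolysis of an α,β-epoxy ketone to a β-hydroxy ketone) while leaving C2–O intact, so the epoxide oxygen stays on C2 as the hydroxyl with the R configuration set in step 9 and the hemiketal appears under neutral, aprotic conditions.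

**Compound list**

1 | 3,5-difluorophenol | Oc1cc(F)cc(F)c1 | starting material
2 | 1-(benzyloxy)-3,5-difluorobenzene | Fc1cc(F)cc(OCc2ccccc2)c1 | intermediate
3 | 4-(benzyloxy)-2,6-difluorobenzoic acid | OC(=O)c1c(F)cc(OCc2ccccc2)cc1F | intermediate
4 | 3-methylbutylmagnesium bromide | CC(C)CC[Mg]Br | starting material
5 | 4-(benzyloxy)-2-fluoro-6-(3-methylbutyl)benzoic acid | CC(C)CCc1cc(OCc2ccccc2)cc(F)c1C(=O)O | intermediate
6 | 4-(benzyloxy)-2-fluoro-6-(3-methylbutyl)benzoyl chloride | CC(C)CCc1cc(OCc2ccccc2)cc(F)c1C(=O)Cl | intermediate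
7 | 4-hydroxy-6-methyl-2H-pyran-2-one (triacetic acid lactone) | Cc1cc(O)cc(=O)o1 | starting material
8 | 4-[(4-methoxybenzyl)oxy]-6-methyl-2H-pyran-2-one | Cc1cc(OCc2ccc(OC)cc2)cc(=O)o1 | intermediate
9 | N-methoxy-N-methylacetamide | CC(=O)N(C)OC | starting material
10 | 4-[(4-methoxybenzyl)oxy]-6-(2-oxopropyl)-2H-pyran-2-one | CC(=O)Cc1cc(OCc2ccc(OC)cc2)cc(=O)o1 | intermediate
11 | 1-[4-(benzyloxy)-2-fluoro-6-(3-methylbutyl)phenyl]-4-{4-[(4-methoxybenzyl)oxy]-2-oxo-2H-pyran-6-yl}butane-1,3-dione | CC(C)CCc1cc(OCc2ccccc2)cc(F)c1C(=O)CC(=O)Cc3cc(OCc4ccc(OC)cc4)cc(=O)o3 | intermediate (not isolated)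
12 | 7-(benzyloxy)-2-({4-[(4-methoxybenzyl)oxy]-2-oxo-2H-pyran-6-yl}methyl)-5-(3-methylbutyl)-4H-chromen-4-one | CC(C)CCc1cc(OCc2ccccc2)cc3c1C(=O)C=C(Cc4cc(OCc5ccc(OC)cc5)cc(=O)o4)O3 | intermediate
13 | 7-(benzyloxy)-2-[(4-hydroxy-2-oxo-2H-pyran-6-yl)methyl]-5-(3-methylbutyl)-4H-chromen-4-one | CC(C)CCc1cc(OCc2ccccc2)cc3c1C(=O)C=C(Cc4cc(O)cc(=O)o4)O3 | intermediate (not isolated)
14 | benzyl 6-{[7-(benzyloxy)-5-(3-methylbutyl)-4-oxo-4H-chromen-2-yl]methyl}-2-oxo-2H-pyran-4-yl carbonate | CC(C)CCc1cc(OCc2ccccc2)cc3c1C(=O)C=C(Cc4cc(OC(=O)OCc5ccccc5)cc(=O)o4)O3 | intermediate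
15 | benzyl 6-{[(2R,3S)-7-(benzyloxy)-2,3-epoxy-5-(3-methylbutyl)-4-oxo-3,4-dihydro-2H-chromen-2-yl]methyl}-2-oxo-2H-pyran-4-yl carbonate | CC(C)CCc1cc(OCc2ccccc2)cc3c1C(=O)[C@@H]4O[C@]4(Cc5cc(OC(=O)OCc6ccccc6)cc(=O)o5)O3 | intermediate
16 | 6-{[(2R)-2,7-dihydroxy-5-(3-methylbutyl)-4-oxo-3,4-dihydro-2H-chromen-2-yl]methyl}-4-hydroxy-2H-pyran-2-one | CC(C)CCc1cc(O)cc2c1C(=O)C[C@@](O)(Cc1cc(O)cc(=O)o1)O2 | target

**Step count and risks**

Total step count: 10. Longest linear sequence: 8 steps (steps 1–4, then 7–10).

Steps most likely to fail: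

Step 9. The oxygen transfer to a trisubstituted, electron-poor chromone alkene may be slow and show poor facial selectivity, and oxidation may drift to the pyranone C5=C6 bond or the doubly activated methylene. The fallback replaces asymmetric catalysis by resolution. It sets out from 14: epoxidation with dimethyldioxirane in acetone at 0 °C should give the racemic cis-fused benzyl 6-{[(2R*,3S*)-7-(benzyloxy)-2,3-epoxy-5-(3-methylbutyl)-4-oxo-3,4-dihydro-2H-chromen-2-yl]methyl}-2-oxo-2H-pyran-4-yl carbonate F1. Preparative chromatography on a chiral stationary phase then separates it into 15, where the route is rejoined, and the (2S,3R)-enantiomer F2, which is set aside.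

Step 10. Three hydrogenolyses must finish together. During that time the liberated acidic hydroxypyranone or the catalyst surface may ionise the C2–O bond of a still intact oxirane (isomerisation towards a 3-hydroxychromone), the pyranone may be over-reduced, or ring B may open and reclose with loss of configuration. The fallback separates the events and opens the oxirane by electron transfer. It sets out from 15: SmI2 (2.2 equiv) in THF–MeOH at −90 °C should cleave only the C3–O bond of the α,β-epoxy ketone and give benzyl 6-{[(2R)-7-(benzyloxy)-2-hydroxy-5-(3-methylbutyl)-4-oxo-3,4-dihydro-2H-chromen-2-yl]methyl}-2-oxo-2H-pyran-4-yl carbonate F3. A short hydrogenolysis (H2, Pd/C, EtOAc) then removes the benzyl ether and the benzyl carbonate and arrives at 16.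

Step 7. The acylation stage may stall: the far more acidic diketone can protonate the dianion, and the doubly ortho-substituted acid chloride may react slowly at carbon and be diverted to O-acylation or diacylation. The fallback makes the C3–C4 bond by aldol addition and oxidation instead of acylation. It sets out from 6: LiAlH(OtBu)3 in THF at −78 °C should give 4-(benzyloxy)-2-fluoro-6-(3-methylbutyl)benzaldehyde F4. Addition of the dianion of 10 (LiN(iPr)2, THF, −78 °C), whose aldolate is not an acid and cannot quench it, should give racemic 6-{4-[4-(benzyloxy)-2-fluoro-6-(3-methylbutyl)phenyl]-4-hydroxy-2-oxobutyl}-4-[(4-methoxybenzyl)oxy]-2H-pyran-2-one F5. Dess–Martin periodinane oxidises this to diketone 11, now isolated, and K2CO3 in DMF at 60 °C closes it to 12, where the route is rejoined.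

**Further compounds**

F1 | step 9 | racemic cis-fused benzyl 6-{[(2R*,3S*)-7-(benzyloxy)-2,3-epoxy-5-(3-methylbutyl)-4-oxo-3,4-dihydro-2H-chromen-2-yl]methyl}-2-oxo-2H-pyran-4-yl carbonate | CC(C)CCc1cc(OCc2ccccc2)cc3c1C(=O)C4OC4(Cc5cc(OC(=O)OCc6ccccc6)cc(=O)o5)O3
F2 | step 9 | benzyl 6-{[(2S,3R)-7-(benzyloxy)-2,3-epoxy-5-(3-methylbutyl)-4-oxo-3,4-dihydro-2H-chromen-2-yl]methyl}-2-oxo-2H-pyran-4-yl carbonate | CC(C)CCc1cc(OCc2ccccc2)cc3c1C(=O)[C@H]4O[C@@]4(Cc5cc(OC(=O)OCc6ccccc6)cc(=O)o5)O3
F3 | step 10 | benzyl 6-{[(2R)-7-(benzyloxy)-2-hydroxy-5-(3-methylbutyl)-4-oxo-3,4-dihydro-2H-chromen-2-yl]methyl}-2-oxo-2H-pyran-4-yl carbonate | CC(C)CCc1cc(OCc2ccccc2)cc3c1C(=O)C[C@@](O)(Cc4cc(OC(=O)OCc5ccccc5)cc(=O)o4)O3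
F4 | step 7 | 4-(benzyloxy)-2-fluoro-6-(3-methylbutyl)benzaldehyde | CC(C)CCc1cc(OCc2ccccc2)cc(F)c1C=O
F5 | step 7 | racemic 6-{4-[4-(benzyloxy)-2-fluoro-6-(3-methylbutyl)phenyl]-4-hydroxy-2-oxobutyl}-4-[(4-methoxybenzyl)oxy]-2H-pyran-2-one | CC(C)CCc1cc(OCc2ccccc2)cc(F)c1C(O)CC(=O)Cc3cc(OCc4ccc(OC)cc4)cc(=O)o3
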